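## Structural features

The target (C24H26O4) is a pentacyclic phthalide dimer. In phthalide-dimer numbering, used here for all atom labels of the target, the unprimed half is a (Z)-3-butylidene-4,5,6,7-tetrahydrophthalide and the primed half is an aromatic phthalide whose C3' is a spiro centre. The halves share a cyclobutane C6–C7–C3'–C8'. It is cis-fused to the six-membered carbocycle along C6–C7, C3' is the spiro carbon of the benzo-lactone, and C8' carries the propyl group. All four cyclobutane carbons are contiguous stereocentres (6S,7R,3'R,8'R). H6, H7 and H8' lie on the convex face together with the aryl group; the propyl group and the lactone oxygen of C3' lie on the concave face, next to the six-membered ring. The fragile parts are the (Z)-enol lactone (nucleophiles, base, E/Z drift), C7–H (vinylogously acidic, with the C3' carboxylate as a β-leaving group) and the contra-thermodynamic endo propyl group, which can epimerise whenever C3' is a ketone. The real difficulty is the fully substituted cyclobutane, with a quaternary spiro centre and an endo substituent, in one absolute configuration. The key step exploits the fact that C6–C7 is the transannular bond of the eight-membered carbocycle C6–C5–C4–C3a–C7a–C7–C3'–C8'. With C3' as an enol ether and C7a as a ketone, the whole core maps onto a 3-alkoxy-4-propylcycloocta-2,4-dienone.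

## Logic of the disconnections

26 ⇒ 25. The bonds C1–C7a and C1–O2 are cut, which removes the lactone carbonyl carbon. The enol lactone is the most sensitive function, and once it exists C7–H is vinylogously acidic, so it is made last. 25 keeps all four stereocentres and both atoms that flank the missing carbon. The forward step must insert one carbon between a vinyl electrophile and an enol oxygen, close on oxygen rather than carbon, and give the Z alkene.

25 ⇒ 24 ⇒ 23 ⇒ 21 + 22. The O–S bond is cut, the side-chain carbonyl is taken back to the carbinol, and C3a–C3 is cut. This removes the five-carbon chain as 22 and leaves 21, which has only the tetracyclic core and one ketone. The forward steps must enolise at C3a and not at C7, because a C7 enolate can expel the C3' carboxylate, and must sulfonylate the ring oxygen of 24.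

21 ⇒ 20 ⇒ 16 + 17 (through 18 and 19). C7a goes back from ketone to protected alcohol, and the aryl–C3' and O–C1' bonds are cut. The spiro centre is best made by adding an aryl nucleophile that already carries the carboxyl carbon to a cyclobutanone, so that lactonisation follows in the same flask. C7a cannot be a ketone at that point: a 1,3-diketone across C7 would be a strained, cleavage-prone 2-acylcyclobutanone. The silyl group has to leave before C7a can be oxidised, and this is placed in the acidic work-up of the addition. The cut removes the arene and the quaternary centre. It demands attack on the convex face, faster than enolisation toward C8'.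

16 ⇒ 15 ⇒ 14. The O–Si bond and then the C8'–H bond are cut, so the cyclobutanone becomes its methyl enol ether. The epimerisable endo-propyl centre is then created late, by kinetic protonation of a flat, strained enol ether. The forward step needs protonation from the convex face and no later equilibration.

14 ⇒ 13 ⇒ 12. The enantiomers are separated at the alcohol, and the alcohol is traced to the ketone. The key step cannot control absolute configuration; the C7a alcohol is both the handle for enzymatic acylation and the masked form of C7a needed later. The demand is one alcohol diastereomer and good enantiomer discrimination.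

12 ⇒ 10 (through 11). The C6–C7 bond is cut. Both the four- and the six-membered ring and both ring-fusion stereocentres disappear, leaving an achiral monocycle in which methoxy (C3'), propyl (C8') and carbonyl (C7a) already sit on the right atoms. The forward step needs clean photoisomerisation of one ring alkene and closure faster than dimerisation.

10 ⇒ 9 ⇒ 8. The C3'–OMe bond is cut and the oxygen pattern is returned to its 1,3-transposed isomer. The obvious shorter preparation of 10 has two flaws: selenoxide dehydrogenation of a 4-propyl-1,3-dione cannot be steered to C4–C5, and orthoformate O-methylation of the ene-dione goes to the less hindered oxygen, which gives 8 and not 10. 8, in contrast, is what kinetic vinylogous-ester enolate chemistry gives naturally. Turning its carbonyl carbon into the chlorine-bearing carbon of 9 exchanges the roles of the two oxygenated carbons by mechanism, not by a selectivity. The demand is that chloride enters at the former carbonyl carbon and that methoxide substitutes there.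

8 ⇒ 5 ⇒ 3 ⇒ 1 + 2 + 4. The C8'=C6 double bond is removed (dehydrogenation), the C8'–propyl bond is cut (alkylation), and the O–methyl bond is cut back to symmetrical 1. Each forward step uses the α'-position of a vinylogous ester, which is the kinetically preferred site. The only open question is the direction of the selenoxide elimination.

## Other disconnections considered

Alternative 1: The whole phthalide ring is cut from C3' (aryl–C3', aryl–C1' and O–C1'). This leaves the protected cyclobutanone (1R,2R,6S,7R)-2-(methoxymethoxy)-7-propylbicyclo[4.2.0]octan-8-one A2.
- Forward step: CsF would release the aryne from 2-(trimethylsilyl)phenyl trifluoromethanesulfonate A3 and tert-butyl isocyanide A4 would add to it. The aryl anion would attack the ketone of A2 on the convex face and the alkoxide would close on the nitrilium carbon, giving the spiro imino-lactone A1.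
- In its favour: three bonds and the spiro ring form in one operation. No ester-bearing Grignard reagent is needed. The medium is only weakly basic, which could spare the epimerisable C8' centre better than step 11 does; on that point it may be the better method.
- Against it here: it replaces only the event that step 11 already achieves in one flask. A2, with three of the four stereocentres, still has to be made, so the core problem is untouched. Ketones are poorer acceptors than aldehydes for the aryne–isocyanide zwitterion, and a hindered, enolisable cyclobutanone is an untested one. A1 needs a further hydrolysis of the N-tert-butyl imidate. Fluoride rules out silyl protection.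
- Comparison: the C3' configuration rests on the same convex-face argument (equal). A carbanion adds to the same carbonyl (equal, possibly milder). It costs about one step more than step 11.

Alternative 2: The C7–C7a bond is cut, leading to achiral 3-(4-oxobutyl)cyclobutan-1-one A5.
- Forward step: a proline-derived secondary amine would form the enamine of A5, which adds to the tethered aldehyde (6-enolexo aldol) to give (1R,2R,6S)-2-hydroxybicyclo[4.2.0]octan-8-one A6, with C6, C7 and C7a set.
- In its favour: absolute configuration would come from a catalyst, with no resolution and no loss of half the material. This is clearly better than the chosen plan. It needs no photochemistry and delivers C7a directly at the alcohol level (equal to 13/14, without a reduction step).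
- Against it here: A6 has no propyl group. Alkylating the cyclobutanone enolate from the convex face would give the exo-propyl epimer, the opposite of the target, so an alkylidene/hydrogenation or kinetic-protonation detour would be needed. Enolisation toward the ring-fusion carbon with β-elimination is an added risk. Enamines of cyclobutanones form reluctantly, and A6 is a retro-aldol-prone β-hydroxy cyclobutanone.
- Comparison: structurally it builds the six-membered ring onto a four-membered ring, whereas the chosen step makes both at once. Mechanistically it is ionic and scalable (better), but it leaves C8' unsolved (worse). Step economy is about equal: roughly four steps to A5, the aldol, protection, two or three steps for the propyl group, then the same endgame.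

Alternative 3: The C6–C8' bond is cut as a retro-1,2-shift, leading to (1R,2R,6R)-7-(but-1-yn-1-yl)-2-[(tert-butyldimethylsilyl)oxy]bicyclo[4.1.0]heptan-7-ol A7.
- Forward step: Ph3PAuCl/AgSbF6 would activate the alkyne and the C3'–C6 cyclopropane bond would migrate to the proximal alkyne carbon, giving (1R,2R,6R,7E)-2-[(tert-butyldimethylsilyl)oxy]-7-propylidenebicyclo[4.2.0]octan-8-one A8.
- In its favour: this is mild, known monovalent-gold chemistry. Hydrogenation of A8 from the convex face would set C8' with the endo propyl group more securely than the kinetic protonation of step 9 (better on that point). An enantiopure six-membered allylic alcohol precursor would avoid resolution (better).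
- Against it here: two cyclopropane bonds (C3'–C6 and C3'–C7) can migrate, and only the inductive effect of the C7a silyloxy group tells them apart. A7 needs a stereocontrolled cyclopropanation and alkynylation of a cyclopropanone equivalent, about five to six steps. A8 is a conjugate acceptor and must be hydrogenated before any aryl addition.
- Comparison: the four-membered ring is grown on an existing six-membered ring, whereas the chosen step creates both rings from a monocycle. The mechanism is ionic rather than photochemical (equal or better for scale). The step count would be about the same or one to two steps shorter, bought with the migration-regiochemistry risk.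

Key step: step 6

Remark 1: Compounds 5–13 are racemic; their SMILES show the enantiomer that is carried forward.
Remark 2: By the sequence rules 10 is (2E,4Z), although both ring double bonds are cis within the ring, because methoxy outranks the ring carbon at C3.
Remark 3 (assumption): hydride is taken to attack 12 on the convex face. If the epimeric alcohol predominated, only the roles of alcohol and acetate in step 8 would be exchanged.

## Route

Step 1
Reactants: 1 cyclooctane-1,3-dione; 2 trimethyl orthoformate
Product: 3 (E)-3-methoxycyclooct-2-en-1-one
Conditions: TsOH·H2O (cat.), MeOH, 25 °C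
Reagents that add atoms: none
Why: Acid-catalysed enol etherification of a symmetrical cyclic 1,3-dione, with the orthoformate as methoxy donor and water scavenger; symmetry makes the regiochemistry unambiguous.

Step 2
Reactants: 3 (E)-3-methoxycyclooct-2-en-1-one; 4 1-iodopropane
Product: 5 rac-(E)-3-methoxy-8-propylcyclooct-2-en-1-one
Conditions: LiN(iPr)2, THF, −78 °C; 4, DMPU, −78 → 0 °C
Reagents that add atoms: none
Why: Stork–Danheiser alkylation: a vinylogous ester is deprotonated kinetically at the α'-carbon (C8) and the enolate is alkylated there; the new stereocentre is removed again in step 3.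

Step 3
Reactants: 5 rac-(E)-3-methoxy-8-propylcyclooct-2-en-1-one
Product: 8 (2E,7Z)-3-methoxy-8-propylcycloocta-2,7-dien-1-one, via alpha-phenylselanyl ketone 6 (not isolated), via selenoxide 7 (not isolated)
Conditions: LiN(iPr)2, THF, −78 °C; PhSeBr; then H2O2, pyridine, CH2Cl2, 0 → 25 °C
Reagents that add atoms: none
Why: Second α'-deprotonation (the only α'-hydrogen left), selenenylation and selenoxide syn-elimination; elimination into the flexible eight-membered ring gives the ring-cis, conjugated C7=C8 alkene, with elimination into the propyl chain as the competing path.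

Step 4
Reactants: 8 (2E,7Z)-3-methoxy-8-propylcycloocta-2,7-dien-1-one
Product: 9 (2E,4Z)-3-chloro-4-propylcycloocta-2,4-dien-1-one
Conditions: (COCl)2, DMF (cat.), CH2Cl2, 0 → 25 °C
Reagents that add atoms: oxalyl chloride, ClC(=O)C(=O)Cl
Why: Vilsmeier-type deoxychlorination of a vinylogous ester: the carbonyl oxygen is acylated, chloride adds to that carbon, the chlorooxalate leaves as CO, CO2 and chloride, and chloride demethylates the resulting methoxyallyl cation. Chlorine therefore ends on the former carbonyl carbon next to the propyl-bearing alkene and the former enol-ether carbon becomes the ketone, so the 1,3-oxygen pattern is transposed by mechanism.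

Step 5
Reactants: 9 (2E,4Z)-3-chloro-4-propylcycloocta-2,4-dien-1-one
Product: 10 (2E,4Z)-3-methoxy-4-propylcycloocta-2,4-dien-1-one
Conditions: NaOMe, MeOH, 0 °C
Reagents that add atoms: sodium methoxide, C[O-].[Na+]
Why: Addition–elimination of methoxide at the β-carbon of a β-chloro enone puts the methoxy group exactly where chlorine was; 1,6-addition at C5 has no leaving group and is reversible.

Step 6
Reactants: 10 (2E,4Z)-3-methoxy-4-propylcycloocta-2,4-dien-1-one
Product: 12 rac-(1S,6R)-8-methoxy-7-propylbicyclo[4.2.0]oct-7-en-2-one, via ring-trans dienone 11 (not isolated)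
Conditions: hν (350 nm, uranium-glass filter), degassed Et2O, 3 mM, −40 °C; then 25 °C in the dark
Reagents that add atoms: none
Why: Excitation of the dienone twists one ring double bond into the ring-trans geometry (11); in the ground state this strained cis,trans-diene closes by a thermally allowed conrotatory 4π electrocyclisation that joins C2 and C5 of the eight-membered ring (C7 and C6 of the target). The closest known reaction type is the photoisomerisation of cycloocta-2,4-dienones and of cycloocta-1,3-diene to cis-bicyclo[4.2.0]oct-7-enes through their cis,trans isomers. The four-membered ring is closed by this conrotatory 4π ring closure; the six-membered ring is closed in the same event as the remainder of the eight-membered ring, that is by transannular C–C bond formation and not by a separate cyclisation. The two new stereocentres C1 and C6 are fixed relative to each other by orbital symmetry and ring geometry, since conrotation of a diene with one trans and one cis ring alkene can only put both hydrogens on the same face (cis fusion); nothing controls the absolute sense, so 12 is racemic and is resolved in step 8. The step needs periselectivity over dimerisation of 11, α-cleavage and secondary photochemistry or double-bond migration of the β,γ-unsaturated ketone 12; high dilution, long-wavelength light that the push–pull dienone absorbs far better than 12, low temperature and immediate reduction serve this. Regiochemistry is not in question because the diene has a single pair of termini, so methoxy ends on C8 and propyl on C7 by construction.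

Step 7
Reactants: 12 rac-(1S,6R)-8-methoxy-7-propylbicyclo[4.2.0]oct-7-en-2-one
Product: 13 rac-(1R,2S,6R)-8-methoxy-7-propylbicyclo[4.2.0]oct-7-en-2-ol
Conditions: NaBH4, MeOH, −40 °C
Reagents that add atoms: none
Why: Hydride addition to the cyclohexanone from the convex face (anti to the cyclobutene) should give mainly the alcohol cis to the four-membered ring; the centre is temporary (reoxidised in step 12) and only has to be uniform for the resolution. Reducing C7a before the cyclobutanone is unmasked also avoids a strained 2-acylcyclobutanone.

Step 8
Reactants: 13 rac-(1R,2S,6R)-8-methoxy-7-propylbicyclo[4.2.0]oct-7-en-2-ol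
Product: 14 (1R,2S,6R)-8-methoxy-7-propylbicyclo[4.2.0]oct-7-en-2-ol
Conditions: Candida antarctica lipase B (immobilised), vinyl acetate, MTBE, 30 °C, stopped just past half conversion
Reagents that add atoms: none
Why: Lipase-catalysed kinetic resolution by transesterification; by the Kazlauskas rule (large group = ring-fusion carbon C1) the (2R)-enantiomer is acetylated faster, so the required (1R,2S,6R)-alcohol is recovered unreacted. This fixes the absolute configuration of C6 and C7 of the target.

Step 9
Reactants: 14 (1R,2S,6R)-8-methoxy-7-propylbicyclo[4.2.0]oct-7-en-2-ol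
Product: 15 (1R,2S,6S,7R)-2-hydroxy-7-propylbicyclo[4.2.0]octan-8-one
Conditions: 0.1 M HCl, THF–H2O, 0 °C
Reagents that add atoms: water, O
Why: Hydrolysis of the strained enol ether: the proton is delivered to C7 on the open convex face (syn to the ring-fusion hydrogens), which leaves the propyl group on the concave face as in the target (C8'); water turns the oxocarbenium ion into the ketone. Cold, brief treatment avoids enolisation toward the more stable exo epimer.

Step 10
Reactants: 15 (1R,2S,6S,7R)-2-hydroxy-7-propylbicyclo[4.2.0]octan-8-one
Product: 16 (1R,2S,6S,7R)-7-propyl-2-[(triethylsilyl)oxy]bicyclo[4.2.0]octan-8-one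
Conditions: Et3SiCl, imidazole, DMF, 0 °C
Reagents that add atoms: chlorotriethylsilane, CC[Si](Cl)(CC)CC
Why: Standard silylation under weakly basic conditions; the silyl ether protects the hydroxyl from the Grignard reagent, blocks retro-aldol of the β-hydroxy cyclobutanone, and comes off in the acidic work-up of step 11.

Step 11
Reactants: 16 (1R,2S,6S,7R)-7-propyl-2-[(triethylsilyl)oxy]bicyclo[4.2.0]octan-8-one; 17 methyl 2-iodobenzoate
Product: 20 (1R,2S,6S,7R,8R)-2-hydroxy-7-propyl-3'H-spiro[bicyclo[4.2.0]octane-8,1'-isobenzofuran]-3'-one, via aryl Grignard reagent 18 (not isolated), via silyl-protected spirolactone 19 (not isolated)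
Conditions: 17, iPrMgCl·LiCl, THF, −40 °C; 16, −40 → 0 °C; then 1 M HCl, 25 °C
Reagents that add atoms: none
Why: Iodine–magnesium exchange gives the ester-bearing aryl Grignard reagent, which adds to the strained cyclobutanone on the convex face (the concave face carries the six-membered ring, the endo propyl group and the silyloxy group); this sets C8 (C3' of the target) with oxygen on the concave face. The tertiary alkoxide lactonises onto the ortho ester and dilute acid removes the silyl group.

Step 12
Reactants: 20 (1R,2S,6S,7R,8R)-2-hydroxy-7-propyl-3'H-spiro[bicyclo[4.2.0]octane-8,1'-isobenzofuran]-3'-one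
Product: 21 (1S,6S,7R,8R)-7-propyl-3'H-spiro[bicyclo[4.2.0]octane-8,1'-isobenzofuran]-2,3'-dione
Conditions: Dess–Martin periodinane, NaHCO3, CH2Cl2, 25 °C
Reagents that add atoms: none
Why: Dess–Martin oxidation under buffered, non-basic conditions, so the ketone forms without enolisation at C1 and the β-elimination of the lactone carboxylate that would follow.

Step 13
Reactants: 21 (1S,6S,7R,8R)-7-propyl-3'H-spiro[bicyclo[4.2.0]octane-8,1'-isobenzofuran]-2,3'-dione; 22 pentanal
Product: 23 (1S,6S,7R,8R)-3-(1-hydroxypentyl)-7-propyl-3'H-spiro[bicyclo[4.2.0]octane-8,1'-isobenzofuran]-2,3'-dione (diastereomer mixture at C3 and the carbinol carbon)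
Conditions: LiN(iPr)2, THF, −78 °C; 22, −78 °C; NH4Cl (aq.)
Reagents that add atoms: none
Why: Kinetic deprotonation at the unhindered methylene C3 (not the ring-fusion methine C1) and aldol addition with one equivalent of base; both new centres are removed in steps 14–16, so the mixture is carried on.

Step 14
Reactants: 23 (1S,6S,7R,8R)-3-(1-hydroxypentyl)-7-propyl-3'H-spiro[bicyclo[4.2.0]octane-8,1'-isobenzofuran]-2,3'-dione
Product: 24 (1S,6S,7R,8R)-3-pentanoyl-7-propyl-3'H-spiro[bicyclo[4.2.0]octane-8,1'-isobenzofuran]-2,3'-dione (largely enolised)
Conditions: Dess–Martin periodinane (1.1 equiv), CH2Cl2, 0 → 25 °C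
Reagents that add atoms: none
Why: Oxidation of a β-hydroxy ketone to the 1,3-diketone; limiting the oxidant avoids further oxidation at C3.

Step 15
Reactants: 24 (1S,6S,7R,8R)-3-pentanoyl-7-propyl-3'H-spiro[bicyclo[4.2.0]octane-8,1'-isobenzofuran]-2,3'-dione
Product: 25 (1S,6S,7R,8R)-3'-oxo-3-pentanoyl-7-propyl-3'H-spiro[bicyclo[4.2.0]oct-2-ene-8,1'-isobenzofuran]-2-yl trifluoromethanesulfonate
Conditions: NaH, THF, 0 °C; Tf2O, −78 → 0 °C
Reagents that add atoms: trifluoromethanesulfonic anhydride, O=S(=O)(OS(=O)(=O)C(F)(F)F)C(F)(F)F
Why: O-Sulfonylation of the sodium enolate of a 2-acylcyclohexanone takes place on the ring oxygen and gives the endocyclic, tetrasubstituted enol triflate conjugated with the side-chain ketone, as is usual for 2-acylcycloalkanones; the leaving group thus sits on C2 (C7a of the target).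

Step 16
Reactants: 25 (1S,6S,7R,8R)-3'-oxo-3-pentanoyl-7-propyl-3'H-spiro[bicyclo[4.2.0]oct-2-ene-8,1'-isobenzofuran]-2-yl trifluoromethanesulfonate
Product: 26 CNP0248594.2, the (3Z,6S,7R,3'R,8'R) phthalide dimer
Conditions: Pd(PPh3)4 (5 mol%), CO (1 atm), Et3N, MeCN, 60 °C
Reagents that add atoms: carbon monoxide, [C-]#[O+]
Why: Oxidative addition of zerovalent palladium to the vinyl triflate, CO insertion and intramolecular trapping of the acylpalladium species by the enol oxygen of the neighbouring pentanoyl group; this is the known carbonylative lactonisation of β-halo and β-triflyloxy enones. Five-membered O-trapping is preferred over C-trapping, and the Z-butylidene isomer, with propyl turned away from C4, is the expected one.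

## Compound list

1 | cyclooctane-1,3-dione | O=C1CCCCCC(=O)C1 | starting material
2 | trimethyl orthoformate | COC(OC)OC | starting material
3 | (E)-3-methoxycyclooct-2-en-1-one (ring-cis alkene) | CO/C1=C/C(=O)CCCCC1 | intermediate
4 | 1-iodopropane | CCCI | starting material
5 | rac-(E)-3-methoxy-8-propylcyclooct-2-en-1-one | CO/C1=C/C(=O)C(CCC)CCCC1 | intermediate
6 | rac-(E)-3-methoxy-8-(phenylselanyl)-8-propylcyclooct-2-en-1-one | CO/C1=C/C(=O)C(CCC)([Se]c2ccccc2)CCCC1 | intermediate
7 | (E)-3-methoxy-8-(phenylseleninyl)-8-propylcyclooct-2-en-1-one | CO/C1=C/C(=O)C(CCC)([Se](=O)c2ccccc2)CCCC1 | intermediate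
8 | (2E,7Z)-3-methoxy-8-propylcycloocta-2,7-dien-1-one (both alkenes ring-cis) | CO/C1=C/C(=O)/C(CCC)=C\CCC1 | intermediate
9 | (2E,4Z)-3-chloro-4-propylcycloocta-2,4-dien-1-one (both alkenes ring-cis) | CCC/C1=C/CCCC(=O)/C=C1/Cl | intermediate
10 | (2E,4Z)-3-methoxy-4-propylcycloocta-2,4-dien-1-one (both alkenes ring-cis) | CCC/C1=C/CCCC(=O)/C=C1/OC | intermediate
11 | (2Z,4Z)-3-methoxy-4-propylcycloocta-2,4-dien-1-one (C2=C3 trans within the ring) | CCC/C1=C/CCCC(=O)/C=C1\OC | intermediate
12 | rac-(1S,6R)-8-methoxy-7-propylbicyclo[4.2.0]oct-7-en-2-one (cis-fused) | O=C2CCC[C@H]1C(CCC)=C(OC)[C@@H]21 | intermediate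
13 | rac-(1R,2S,6R)-8-methoxy-7-propylbicyclo[4.2.0]oct-7-en-2-ol (OH cis to the cyclobutene) | O[C@H]2CCC[C@H]1C(CCC)=C(OC)[C@@H]21 | intermediate
14 | (1R,2S,6R)-8-methoxy-7-propylbicyclo[4.2.0]oct-7-en-2-ol | O[C@H]2CCC[C@H]1C(CCC)=C(OC)[C@@H]21 | intermediate
15 | (1R,2S,6S,7R)-2-hydroxy-7-propylbicyclo[4.2.0]octan-8-one (propyl endo) | O[C@H]2CCC[C@H]1[C@@H](CCC)C(=O)[C@@H]21 | intermediate
16 | (1R,2S,6S,7R)-7-propyl-2-[(triethylsilyl)oxy]bicyclo[4.2.0]octan-8-one | CC[Si](CC)(CC)O[C@H]2CCC[C@H]1[C@@H](CCC)C(=O)[C@@H]21 | intermediate
17 | methyl 2-iodobenzoate | COC(=O)c1ccccc1I | starting material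
18 | [2-(methoxycarbonyl)phenyl]magnesium chloride (LiCl complex) | COC(=O)c1ccccc1[Mg]Cl | intermediate
19 | (1R,2S,6S,7R,8R)-7-propyl-2-[(triethylsilyl)oxy]-3'H-spiro[bicyclo[4.2.0]octane-8,1'-isobenzofuran]-3'-one | CC[Si](CC)(CC)O[C@H]2CCC[C@H]1[C@@H](CCC)[C@@]3(OC(=O)c4ccccc43)[C@@H]21 | intermediate
20 | (1R,2S,6S,7R,8R)-2-hydroxy-7-propyl-3'H-spiro[bicyclo[4.2.0]octane-8,1'-isobenzofuran]-3'-one | O[C@H]2CCC[C@H]1[C@@H](CCC)[C@@]3(OC(=O)c4ccccc43)[C@@H]21 | intermediate
21 | (1S,6S,7R,8R)-7-propyl-3'H-spiro[bicyclo[4.2.0]octane-8,1'-isobenzofuran]-2,3'-dione | O=C2CCC[C@H]1[C@@H](CCC)[C@@]3(OC(=O)c4ccccc43)[C@@H]21 | intermediate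
22 | pentanal | CCCCC=O | starting material
23 | (1S,6S,7R,8R)-3-(1-hydroxypentyl)-7-propyl-3'H-spiro[bicyclo[4.2.0]octane-8,1'-isobenzofuran]-2,3'-dione (diastereomer mixture) | O=C2C(C(O)CCCC)CC[C@H]1[C@@H](CCC)[C@@]3(OC(=O)c4ccccc43)[C@@H]21 | intermediate
24 | (1S,6S,7R,8R)-3-pentanoyl-7-propyl-3'H-spiro[bicyclo[4.2.0]octane-8,1'-isobenzofuran]-2,3'-dione | O=C2C(C(=O)CCCC)CC[C@H]1[C@@H](CCC)[C@@]3(OC(=O)c4ccccc43)[C@@H]21 | intermediate
25 | (1S,6S,7R,8R)-3'-oxo-3-pentanoyl-7-propyl-3'H-spiro[bicyclo[4.2.0]oct-2-ene-8,1'-isobenzofuran]-2-yl trifluoromethanesulfonate | FC(F)(F)S(=O)(=O)OC2=C(C(=O)CCCC)CC[C@H]1[C@@H](CCC)[C@@]3(OC(=O)c4ccccc43)[C@@H]21 | intermediate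
26 | CNP0248594.2, (3Z,6S,7R,3'R,8'R) in phthalide-dimer numbering | CCC/C=C1\OC(=O)C2=C1CC[C@H]1[C@@H](CCC)[C@@]3(OC(=O)c4ccccc43)[C@@H]21 | target

## Step count and least certain steps

Total step count: 16. Longest linear sequence: 16 steps (1 → 26).

Step 6 (key step). What may go wrong:
- bimolecular [2+2] or Diels–Alder-type dimerisation of the strained ring-trans isomer, faster than its closure;
- relaxation back to 10 without net conversion;
- α-cleavage of the excited ketone;
- secondary photoreaction (1,3-acyl shift) or double-bond migration of the β,γ-unsaturated ketone once it accumulates.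

Fallback, setting out from 10 and returning at 12: the chromophore is changed from a dienone to a plain 2-alkoxy-1,3-diene. Reduction with NaBH4/CeCl3·7H2O (MeOH, −78 °C, base-washed glassware because of the acid-labile allylic alcohol) would give rac-(2E,4Z)-3-methoxy-4-propylcycloocta-2,4-dien-1-ol F1. Triplet-sensitised irradiation (acetophenone, pentane) followed by gentle warming would take it through its cis,trans isomer to rac-8-methoxy-7-propylbicyclo[4.2.0]oct-7-en-2-ol as a mixture of C2 epimers F2, as known for cycloocta-1,3-diene itself. Buffered Dess–Martin oxidation would converge the epimers to 12.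

Step 4. What may go wrong:
- chloride fails to add at the hindered former carbonyl carbon, so untransposed material returns on work-up;
- chloride adds at the remote alkene terminus of the dienyl cation;
- the β-chloro dienone hydrolyses during isolation.

Fallback, setting out from 8 and returning at 10: dilute aqueous HCl in THF would hydrolyse 8 to (Z)-4-propylcyclooct-4-ene-1,3-dione F3. Acid-catalysed enol etherification with 2 in MeOH under equilibrating conditions would give both enol ethers; 10 is separated by chromatography and recovered 8 is recycled through F3.

Step 9. What may go wrong: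
- protonation on the concave face;
- acid-catalysed enolisation of the cyclobutanone after hydrolysis, which erodes the endo configuration at C7 (C8' of the target).

Fallback, setting out from 14 and returning at 15: the stereocentre is set by hydrogenation instead of protonation. PhSeCl in wet MeCN would selenenylate the enol ether at its nucleophilic carbon and release the ketone, giving (1R,2S,6R)-2-hydroxy-7-(phenylselanyl)-7-propylbicyclo[4.2.0]octan-8-one F4. Oxidation with H2O2 and syn-elimination, which must go into the side chain because the ring alternative is a cyclobutenone, would give (1R,2S,6R,7E)-2-hydroxy-7-propylidenebicyclo[4.2.0]octan-8-one F5. Hydrogenation over Pd/C from the convex face would deliver 15 with the endo propyl group.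

Step 11. What may go wrong:
- enolisation of the cyclobutanone by the basic, hindered Grignard reagent, returning ketone epimerised at C7;
- β-elimination of the silyloxy group;
- incomplete lactonisation of a crowded alkoxide.

Fallback, setting out from 16 and returning at 20: the carboxyl carbon is introduced after the addition. 1-Bromo-2-iodobenzene and iPrMgCl (THF, −20 °C) would give the smaller and more nucleophilic (2-bromophenyl)magnesium chloride F6. With CeCl3 it would add to 16 on the convex face to give (1R,2S,6S,7R,8R)-8-(2-bromophenyl)-7-propyl-2-[(triethylsilyl)oxy]bicyclo[4.2.0]octan-8-ol F7. Carbonylative lactonisation of the ortho-bromo carbinol (Pd(OAc)2, Ph2P(CH2)3PPh2, CO, Et3N, DMF, 100 °C) would give 19, and 1 M HCl would give 20.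

Step 3. What may go wrong: selenoxide elimination into the propyl chain (exocyclic alkene) competes with elimination into the ring.

Fallback, setting out from 3 and returning at 8: the alkene is made first and the propyl group is attached by cross-coupling. LiN(iPr)2/PhSeBr on 3 would give rac-(E)-3-methoxy-8-(phenylselanyl)cyclooct-2-en-1-one F8. H2O2 would give (2E,7Z)-3-methoxycycloocta-2,7-dien-1-one F9, where only ring hydrogens are available for elimination. I2/pyridine would iodinate the α-position of the new enone to give (2E,7E)-8-iodo-3-methoxycycloocta-2,7-dien-1-one F10. Negishi coupling with n-PrZnBr and PdCl2(dppf) would give 8.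

## Further compounds

F1 | step 6 | rac-(2E,4Z)-3-methoxy-4-propylcycloocta-2,4-dien-1-ol | CCC/C1=C/CCCC(O)/C=C1/OC
F2 | step 6 | rac-8-methoxy-7-propylbicyclo[4.2.0]oct-7-en-2-ol, cis-fused, mixture of C2 epimers | OC2CCC[C@H]1C(CCC)=C(OC)[C@@H]21
F3 | step 4 | (Z)-4-propylcyclooct-4-ene-1,3-dione | CCC/C1=C/CCCC(=O)CC1=O
F4 | step 9 | (1R,2S,6R)-2-hydroxy-7-(phenylselanyl)-7-propylbicyclo[4.2.0]octan-8-one, selenium on the convex face | O[C@H]2CCC[C@H]1[C@](CCC)([Se]c3ccccc3)C(=O)[C@@H]21
F5 | step 9 | (1R,2S,6R,7E)-2-hydroxy-7-propylidenebicyclo[4.2.0]octan-8-one | O[C@H]2CCC[C@H]1/C(=C\CC)C(=O)[C@@H]21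
F6 | step 11 | (2-bromophenyl)magnesium chloride | Brc1ccccc1[Mg]Cl
F7 | step 11 | (1R,2S,6S,7R,8R)-8-(2-bromophenyl)-7-propyl-2-[(triethylsilyl)oxy]bicyclo[4.2.0]octan-8-ol | CC[Si](CC)(CC)O[C@H]2CCC[C@H]1[C@@H](CCC)[C@](O)(c3ccccc3Br)[C@@H]21
F8 | step 3 | rac-(E)-3-methoxy-8-(phenylselanyl)cyclooct-2-en-1-one | CO/C1=C/C(=O)C([Se]c2ccccc2)CCCC1
F9 | step 3 | (2E,7Z)-3-methoxycycloocta-2,7-dien-1-one | CO/C1=C/C(=O)/C=C\CCC1
F10 | step 3 | (2E,7E)-8-iodo-3-methoxycycloocta-2,7-dien-1-one (both alkenes ring-cis) | CO/C1=C/C(=O)/C(I)=C\CCC1
A1 | alternative 1 | (1R,2R,6S,7R,8R)-N-tert-butyl-2-(methoxymethoxy)-7-propyl-3'H-spiro[bicyclo[4.2.0]octane-8,1'-isobenzofuran]-3'-imine | [C@@H]2(OCOC)CCC[C@H]1[C@@H](CCC)[C@@]3(O/C(=N\C(C)(C)C)c4ccccc43)[C@@H]21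
A2 | alternative 1 | (1R,2R,6S,7R)-2-(methoxymethoxy)-7-propylbicyclo[4.2.0]octan-8-one | [C@@H]2(OCOC)CCC[C@H]1[C@@H](CCC)C(=O)[C@@H]21
A3 | alternative 1 | 2-(trimethylsilyl)phenyl trifluoromethanesulfonate | C[Si](C)(C)c1ccccc1OS(=O)(=O)C(F)(F)F
A4 | alternative 1 | tert-butyl isocyanide | CC(C)(C)[N+]#[C-]
A5 | alternative 2 | 3-(4-oxobutyl)cyclobutan-1-one | O=CCCCC1CC(=O)C1
A6 | alternative 2 | (1R,2R,6S)-2-hydroxybicyclo[4.2.0]octan-8-one | O[C@@H]2CCC[C@H]1CC(=O)[C@@H]21
A7 | alternative 3 | (1R,2R,6R)-7-(but-1-yn-1-yl)-2-[(tert-butyldimethylsilyl)oxy]bicyclo[4.1.0]heptan-7-ol | [C@@H]2(O[Si](C)(C)C(C)(C)C)CCC[C@H]1C(O)(C#CCC)[C@@H]21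
A8 | alternative 3 | (1R,2R,6R,7E)-2-[(tert-butyldimethylsilyl)oxy]-7-propylidenebicyclo[4.2.0]octan-8-one | [C@@H]2(O[Si](C)(C)C(C)(C)C)CCC[C@H]1/C(=C\CC)C(=O)[C@@H]21
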